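(The readings were computed from invented constants, noise included.)

One percent of the E charged is 0.200 mM in this flask, and the meeting began by agreeing to count Z and chains begun alike in millimolar, a chain length being the ratio of the two.

in all of them: E 20 mM
- Friday's: Q 6 mM; J 0.38 mol%; run made earlier
- Thursday's: Q 6 mM; J 1.5 mol%; run made earlier
- flask: Q 6.00 mM; J 0.75 mol%; time 12 min

- Friday's (time / min: Z / %, E / %): 2.00: 4, 85; 5.00: 6, 73; 10.0: 11, 64; 15.0: 17, 57
- Thursday's (time / min: Z / %, E / %): 1.00: 2, 88; 2.50: 12, 77; 6.00: 17, 59; 15.0: 31, 41

(standard deviation of a reading: 2 percentage points)

- the average divides the monomer in chains by the number of chains begun, living and dead together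
- the earlier runs do not show the number of chains; that part of a forecast is a guess

- whether the average number of monomer units in a chain (chains begun, living or dead) reaches 10 by 12 min (no / yes)
- average number of monomer units in a chain (chains begun, living or dead) at 12 min

The chair noted that the runs show Z but no count of chains, so the first speaker proposed to bound the length instead of reading it. She argued that if one J begins at most one chain, the chains in this flask stay within the J charged, 0.150 mM.

The second speaker supplied Z. At 15.0 min, Friday's run read 17% and Thursday's 31%, each with a scatter of 2 percentage points. This flask has twice Friday's loading and half Thursday's, so he took the geometric mean of the two readings and scaled it in proportion to time, which gave Z near 18.4% at 12 min.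

Dividing Z in millimolar by that J charge gave 24.5, which she named the floor length: Z over J charged, the lowest average length under her assumption. A floor of 10 needs Z of 7.50%, less than the expected Z, and the meeting put that crossing near 4.90 min. It minuted yes, with the length expected at or above the floor if her assumption held; a third speaker called any higher figure a guess.

The forecast, unlike this reckoning, puts a figure on that guess: yes, with 80 in a range of 25 to 300, on the ground that “J is only partly consumed”.

The flask gives yes and a length of 40.9 at 12 min, with the wanted length reached at 2.25 min, earlier than the crossing.

    E + J → D + Z (k = 3.40 /M/s)
    E + D → Z + D, rate k2*[D]*[E] (k = 4.10 /M/s)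
    J → X (k = 0.00280 /s)
    2 J → G (k = 290 /M/s)
    Q + E → L (k = 0.250 /M/s)

The Z of 19.2% at 12.0 min makes this flask's floor 25.5, below its length, so 62.4% of the J charged had begun chains by then, the initiator efficiency. Thursday's run, at twice this loading, has a floor of 20.7 from its reading at 15.0 min. In this flask J fell to 0.364% of its charge by 1.20 min while D rose to 0.0930 mM and Q took up E to give L, half of that step's turnover up to 12 min being done by 2.28 min. D then held at 0.0936 mM through 12.0 min while growth on D carried Z to 19.2%, and by then E went to L at 0.32 of its rate to Z.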